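The pyran ring of the 2H‑chromene is cut at O1–C8a and C4–C4a: the benzene ring then becomes an aryne across C4a–C8a and the unit O1–C2(Me2)–C3–C4 becomes 3‑methylbut‑2‑enal. The feature exploited is that C8a and C4a are neighbours in the benzene ring and that the C5 oxygen flanks C4a, which polarises the aryne. In one operation the key step forms O1–C8a, C4–C4a and O1–C2 and closes the pyran ring with a single orientation. Its precursor is an ortho‑silyl aryl triflate bearing OMOM (the later C5 hydroxyl) next to silicon and the C7 methoxy group; the C6 diketone arm follows by lithiation and two acylations.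

Key step: step 5

Assumption: the target is drawn as its 1,3‑diketo tautomer; it should exist largely as the chelated enol forms of the same compound, and the diketo SMILES is used throughout.

Step 1
Reactants: 1 5-methoxyresorcinol (5-methoxybenzene-1,3-diol)
Product: 2 3-methoxy-5-(methoxymethoxy)phenol
Conditions: MOMCl (1.0 equiv), i-Pr2NEt (1.1 equiv), THF, 0 °C to rt; chromatography, recovered 1 and bis-MOM ether recycled
Reagents that add atoms: chloromethyl methyl ether, COCCl
Why: O-Alkylation of a phenol by the chloromethyl ether (SN2-type acetal formation) with one equivalent of reagent should protect one of the two equivalent hydroxyls, the statistical by-products (bis-MOM ether and unreacted 1) being separable and recyclable.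

Step 2
Reactants: 2 3-methoxy-5-(methoxymethoxy)phenol
Product: 3 3-methoxy-5-(methoxymethoxy)phenyl propan-2-ylcarbamate
Conditions: i-PrNCO (1.2 equiv), Et3N (0.2 equiv), CH2Cl2, rt
Reagents that add atoms: isopropyl isocyanate, CC(C)N=C=O
Why: Base-catalysed addition of the phenol to the isocyanate (carbamoylation) installs an N-isopropyl carbamate, a powerful ortho-directing group that can later be removed under mild basic conditions.

Step 3
Reactants: 3 3-methoxy-5-(methoxymethoxy)phenyl propan-2-ylcarbamate
Product: 7 5-methoxy-3-(methoxymethoxy)-2-(trimethylsilyl)phenyl propan-2-ylcarbamate, via N-silyl carbamate 4 (not isolated), via aryllithium 5 (not isolated), via bis-silyl carbamate 6 (not isolated)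
Conditions: TMSOTf (1.05 equiv), TMEDA (1.1 equiv), Et2O, 0 °C to rt; then TMEDA (2 equiv), n-BuLi (2.2 equiv), –78 °C; then TMSCl (3.5 equiv), –78 °C to rt; aq. NH4Cl
Reagents that add atoms: chlorotrimethylsilane, C[Si](C)(C)Cl
Why: Directed ortho-metalation, in which the carbamate N–H is first masked as the N-silyl derivative 4 so that the carbamate survives n-BuLi, lithiation is expected at the ring carbon flanked by the two strongest directing groups (carbamate and OMOM rather than carbamate and OMe) to give 5, TMSCl silylates that carbon, and the labile N–Si bond of 6 is hydrolysed on work-up.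

Step 4
Reactants: 7 5-methoxy-3-(methoxymethoxy)-2-(trimethylsilyl)phenyl propan-2-ylcarbamate
Product: 9 5-methoxy-3-(methoxymethoxy)-2-(trimethylsilyl)phenyl trifluoromethanesulfonate, via silyl phenol 8 (not isolated)
Conditions: Et2NH (1.5 equiv), DBU (1.5 equiv), MeCN, 40 °C; then PhNTf2 (1.5 equiv), rt
Reagents that add atoms: N-phenylbis(trifluoromethanesulfonimide), O=S(=O)(N(c1ccccc1)S(=O)(=O)C(F)(F)F)C(F)(F)F
Why: Base-induced E1cB cleavage of the N-monoalkyl carbamate (the released isopropyl isocyanate being scavenged by Et2NH as a urea) unmasks phenol 8, which is O-triflated in the same flask by PhNTf2 under mildly basic, non-protic conditions that should leave the neighbouring C–Si bond and the MOM acetal intact.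

Step 5
Reactants: 9 5-methoxy-3-(methoxymethoxy)-2-(trimethylsilyl)phenyl trifluoromethanesulfonate; 10 3-methylbut-2-enal
Product: 14 7-methoxy-5-(methoxymethoxy)-2,2-dimethyl-2H-chromene, via aryne 11 (not isolated), via benzoxete 12 (not isolated), via ortho-quinone methide 13 (not isolated)
Conditions: CsF (3 equiv), 10 (5 equiv), MeCN, 25 to 40 °C, slow addition of 9
Reagents that add atoms: none
Why: Fluoride attacks silicon in 9 and the ortho triflate leaves, giving aryne 11 whose triple bond (the future C4a–C8a bond) is distorted by the σ-withdrawing C5 OMOM group, so the carbonyl oxygen of 10 should add at the remote carbon C8a while the aryl anion develops at C4a, next to the C–O bond that stabilises it, and then closes on the activated carbonyl carbon to benzoxete 12 (formal [2+2], four-membered ring closed by the C4a–C4 bond). The strained benzoxete opens by thermal 4π electrocyclic ring opening to ortho-quinone methide 13, whose Z-configured oxatriene closes the pyran ring by a thermal disrotatory oxa-6π electrocyclisation that forms O1–C2 and restores the aromatic ring. The closest known reaction type is the aryne insertion into the C=O bond of aldehydes and formamides, which includes the formation of 2H-chromenes from arynes and α,β-unsaturated aldehydes. No stereocentre is created, because C2 carries two methyl groups. The step needs one orientation of addition across the aryne (oxygen at C8a, carbon at C4a), secured by the 3-alkoxy substituent as in 3-methoxybenzyne chemistry, and a preference for carbonyl addition over ene or [4+2] pathways, which the neutral fluoride conditions and excess enal should favour; slow addition of 9 keeps the aryne concentration low so that 13 cyclises before a second aryne can intercept it.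

Step 6
Reactants: 14 7-methoxy-5-(methoxymethoxy)-2,2-dimethyl-2H-chromene; 15 N-methoxy-N-methylacetamide
Product: 18 1-[7-methoxy-5-(methoxymethoxy)-2,2-dimethyl-2H-chromen-6-yl]ethan-1-one, via 6-lithiochromene 16 (not isolated), via tetrahedral lithium adduct 17 (not isolated)
Conditions: n-BuLi (1.2 equiv), THF, 0 °C; then 15 (1.5 equiv), –78 to 0 °C; H2O
Reagents that add atoms: none
Why: Directed ortho-metalation followed by a Weinreb ketone synthesis, in which n-BuLi should remove the C6 proton, the only one flanked by the chelating OMOM group and OMe, and aryllithium 16 adds only once to the N-methoxy-N-methyl amide because chelate 17 persists until aqueous work-up.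

Step 7
Reactants: 18 1-[7-methoxy-5-(methoxymethoxy)-2,2-dimethyl-2H-chromen-6-yl]ethan-1-one
Product: 19 1-(5-hydroxy-7-methoxy-2,2-dimethyl-2H-chromen-6-yl)ethan-1-one
Conditions: conc. aq. HCl (0.5 equiv), MeOH, rt to 40 °C
Reagents that add atoms: none
Why: Acid-catalysed transacetalisation of the aryl MOM ether to methanol should proceed readily at a phenol that becomes hydrogen-bonded to the ortho acetyl group, under conditions dilute and cool enough to spare the acid-sensitive C3=C4 alkene of the chromene.

Step 8
Reactants: 19 1-(5-hydroxy-7-methoxy-2,2-dimethyl-2H-chromen-6-yl)ethan-1-one; 20 benzoyl chloride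
Product: 23 1-(5-hydroxy-7-methoxy-2,2-dimethyl-2H-chromen-6-yl)-3-phenylpropane-1,3-dione, via dilithium enolate 21 (not isolated), via dilithium diketonate 22 (not isolated)
Conditions: LiN(SiMe3)2 (4 equiv), THF, –78 to –10 °C; then 20 (1.05 equiv), –78 °C to rt; cold dilute aq. HCl to pH 5
Reagents that add atoms: none
Why: Claisen-type C-acylation run as a one-flask Baker–Venkataraman synthesis, in which excess LiN(SiMe3)2 forms phenoxide–enolate 21, its carbon terminus (or, after O-benzoylation, the derived ester by intramolecular acyl transfer) takes up the benzoyl group, the extra base stores the product as diketonate 22, and the final mild protonation avoids the acid-induced cyclodehydration of the ortho-hydroxy diketone to a flavone.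

Compound list
1 | 5-methoxyresorcinol (5-methoxybenzene-1,3-diol) | COc1cc(O)cc(O)c1 | starting material
2 | 3-methoxy-5-(methoxymethoxy)phenol | COCOc1cc(O)cc(OC)c1 | intermediate
3 | 3-methoxy-5-(methoxymethoxy)phenyl propan-2-ylcarbamate | COCOc1cc(OC)cc(OC(=O)NC(C)C)c1 | intermediate
4 | 3-methoxy-5-(methoxymethoxy)phenyl propan-2-yl(trimethylsilyl)carbamate (N-silyl carbamate) | COCOc1cc(OC)cc(OC(=O)N(C(C)C)[Si](C)(C)C)c1 | intermediate
5 | 2-lithio derivative of 4, lithium on the ring carbon between the carbamate and OMOM (aryllithium) | COCOc1cc(OC)cc(OC(=O)N(C(C)C)[Si](C)(C)C)c1[Li] | intermediate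
6 | 5-methoxy-3-(methoxymethoxy)-2-(trimethylsilyl)phenyl propan-2-yl(trimethylsilyl)carbamate (bis-silyl carbamate) | COCOc1cc(OC)cc(OC(=O)N(C(C)C)[Si](C)(C)C)c1[Si](C)(C)C | intermediate
7 | 5-methoxy-3-(methoxymethoxy)-2-(trimethylsilyl)phenyl propan-2-ylcarbamate | COCOc1cc(OC)cc(OC(=O)NC(C)C)c1[Si](C)(C)C | intermediate
8 | 5-methoxy-3-(methoxymethoxy)-2-(trimethylsilyl)phenol (silyl phenol) | COCOc1cc(OC)cc(O)c1[Si](C)(C)C | intermediate
9 | 5-methoxy-3-(methoxymethoxy)-2-(trimethylsilyl)phenyl trifluoromethanesulfonate | COCOc1cc(OC)cc(OS(=O)(=O)C(F)(F)F)c1[Si](C)(C)C | intermediate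
10 | 3-methylbut-2-enal | CC(C)=CC=O | starting material
11 | 5-methoxy-3-(methoxymethoxy)benzyne (1,2-didehydrobenzene; aryne) | COCOC1=CC(OC)=CC#C1 | intermediate
12 | 5-methoxy-3-(methoxymethoxy)-2-(2-methylprop-1-en-1-yl)-2H-benzo[b]oxete (racemic; benzoxete) | COCOc1cc(OC)cc2OC(C=C(C)C)c12 | intermediate
13 | (6Z)-3-methoxy-5-(methoxymethoxy)-6-(3-methylbut-2-en-1-ylidene)cyclohexa-2,4-dien-1-one (ortho-quinone methide) | O=C1C=C(OC)C=C(OCOC)/C1=C/C=C(C)C | intermediate
14 | 7-methoxy-5-(methoxymethoxy)-2,2-dimethyl-2H-chromene | COCOc1cc(OC)cc2OC(C)(C)C=Cc12 | intermediate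
15 | N-methoxy-N-methylacetamide | CON(C)C(C)=O | starting material
16 | [7-methoxy-5-(methoxymethoxy)-2,2-dimethyl-2H-chromen-6-yl]lithium (6-lithiochromene) | COCOc1c([Li])c(OC)cc2OC(C)(C)C=Cc12 | intermediate
17 | lithium 1-[7-methoxy-5-(methoxymethoxy)-2,2-dimethyl-2H-chromen-6-yl]-1-[methoxy(methyl)amino]ethan-1-olate (racemic; tetrahedral adduct) | COCOc1c(C(C)(O[Li])N(C)OC)c(OC)cc2OC(C)(C)C=Cc12 | intermediate
18 | 1-[7-methoxy-5-(methoxymethoxy)-2,2-dimethyl-2H-chromen-6-yl]ethan-1-one | COCOc1c(C(C)=O)c(OC)cc2OC(C)(C)C=Cc12 | intermediate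
19 | 1-(5-hydroxy-7-methoxy-2,2-dimethyl-2H-chromen-6-yl)ethan-1-one | COc1cc2OC(C)(C)C=Cc2c(O)c1C(C)=O | intermediate
20 | benzoyl chloride | O=C(Cl)c1ccccc1 | starting material
21 | dilithium phenoxide–enolate of 19 (dilithium enolate) | COc1cc2OC(C)(C)C=Cc2c(O[Li])c1C(=C)O[Li] | intermediate
22 | dilithium phenoxide–(Z)-enolate of the target diketone (dilithium diketonate) | COc1cc2OC(C)(C)C=Cc2c(O[Li])c1C(=O)/C=C(\O[Li])c1ccccc1 | intermediate
23 | 1-(5-hydroxy-7-methoxy-2,2-dimethyl-2H-chromen-6-yl)-3-phenylpropane-1,3-dione | COc1cc2c(c(O)c1C(=O)CC(=O)c1ccccc1)C=CC(C)(C)O2 | target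

Total step count: 8. Longest linear sequence: 8 steps (1 to 23).

Steps most likely to fail

Risk 1 (step 5, the key step). The ortho-quinone methide may be intercepted by a second aryne, the aryne may react with the enal by ene or [4+2] pathways, or the orientation of addition may erode. The fallback builds the pyran ring without an aryne and relies on symmetry for regiocontrol; it sets out from 1 (with 10) and comes back to the route at 14. Exhaustive protection of 1 (MOMCl 2.5 equiv, i-Pr2NEt, CH2Cl2) would give 1-methoxy-3,5-bis(methoxymethoxy)benzene F1. n-BuLi in THF at 0 °C should lithiate the carbon flanked by both OMOM groups to give [4-methoxy-2,6-bis(methoxymethoxy)phenyl]lithium F2, which adds to 10 at –78 °C to give, after water quench, racemic 1-[4-methoxy-2,6-bis(methoxymethoxy)phenyl]-3-methylbut-2-en-1-ol F3. Dilute HCl in MeOH at rt should remove both MOM groups and ionise the doubly activated carbinol. Either of the two equivalent phenolic oxygens then closes on the tertiary allylic terminus, so 7-methoxy-2,2-dimethyl-2H-chromen-5-ol F4 is the only possible regioisomer. Re-protection (MOMCl, i-Pr2NEt, CH2Cl2) returns 14.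

Risk 2 (step 3). Lithiation may occur between the carbamate and OMe instead of between the carbamate and OMOM, the carbamoyl group may migrate to carbon (anionic ortho-Fries) on warming, or the MOM acetal may be lost to the silyl triflate. The fallback replaces carbamate-directed silylation by a bromide and a retro-Brook silyl shift; it sets out from 1 and comes back to the route at 9. The bis-MOM ether 1-methoxy-3,5-bis(methoxymethoxy)benzene F1 is lithiated as above to [4-methoxy-2,6-bis(methoxymethoxy)phenyl]lithium F2 and quenched with 1,2-dibromotetrachloroethane to give 2-bromo-5-methoxy-1,3-bis(methoxymethoxy)benzene F5. Partial methanolysis (catalytic HCl, MeOH, 0 °C, stopped at about half conversion, F5 recycled) should give 2-bromo-5-methoxy-3-(methoxymethoxy)phenol F6. O-Silylation with HN(SiMe3)2 in THF at reflux gives [2-bromo-5-methoxy-3-(methoxymethoxy)phenoxy]trimethylsilane F7. n-BuLi at –78 °C then triggers bromine–lithium exchange and a 1,3 oxygen-to-carbon silyl migration to lithium 5-methoxy-3-(methoxymethoxy)-2-(trimethylsilyl)phenolate F8, which is trapped in the same flask with Tf2O to give 9.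

Risk 3 (step 6). Lithiation may occur at C8 (between OMe and O1) instead of C6, n-BuLi may add to the styrene-type C3=C4 bond, or the hindered aryllithium may enolise the amide instead of adding to it. The fallback uses the free C5 phenol to direct functionalisation to C6; it sets out from 14 and comes back to the route at 19. Methanolysis of the MOM ether (catalytic HCl, MeOH, rt) gives 7-methoxy-2,2-dimethyl-2H-chromen-5-ol F4. ortho-Formylation (MgCl2, Et3N, paraformaldehyde, MeCN, reflux) can take place only at C6, the single free ortho position, and should give 5-hydroxy-7-methoxy-2,2-dimethyl-2H-chromene-6-carbaldehyde F9. MeMgBr (2.5 equiv, THF, 0 °C) gives racemic 6-(1-hydroxyethyl)-7-methoxy-2,2-dimethyl-2H-chromen-5-ol F10, and MnO2 in CH2Cl2 oxidises the benzylic alcohol to 19.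

Further compounds
F1 | step 5 | 1-methoxy-3,5-bis(methoxymethoxy)benzene | COCOc1cc(OC)cc(OCOC)c1
F2 | step 5 | [4-methoxy-2,6-bis(methoxymethoxy)phenyl]lithium | COCOc1cc(OC)cc(OCOC)c1[Li]
F3 | step 5 | 1-[4-methoxy-2,6-bis(methoxymethoxy)phenyl]-3-methylbut-2-en-1-ol (racemic) | COCOc1cc(OC)cc(OCOC)c1C(O)C=C(C)C
F4 | step 5 | 7-methoxy-2,2-dimethyl-2H-chromen-5-ol | COc1cc(O)c2C=CC(C)(C)Oc2c1
F5 | step 3 | 2-bromo-5-methoxy-1,3-bis(methoxymethoxy)benzene | COCOc1cc(OC)cc(OCOC)c1Br
F6 | step 3 | 2-bromo-5-methoxy-3-(methoxymethoxy)phenol | COCOc1cc(OC)cc(O)c1Br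
F7 | step 3 | [2-bromo-5-methoxy-3-(methoxymethoxy)phenoxy]trimethylsilane | COCOc1cc(OC)cc(O[Si](C)(C)C)c1Br
F8 | step 3 | lithium 5-methoxy-3-(methoxymethoxy)-2-(trimethylsilyl)phenolate | COCOc1cc(OC)cc(O[Li])c1[Si](C)(C)C
F9 | step 6 | 5-hydroxy-7-methoxy-2,2-dimethyl-2H-chromene-6-carbaldehyde | COc1cc2OC(C)(C)C=Cc2c(O)c1C=O
F10 | step 6 | 6-(1-hydroxyethyl)-7-methoxy-2,2-dimethyl-2H-chromen-5-ol (racemic) | COc1cc2OC(C)(C)C=Cc2c(O)c1C(C)O
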